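**Retrosynthetic overview**

1. The target consists of two trans-2-aryl-2,3-dihydrobenzofurans (ring A carries the 6-styryl group, ring B the 3-(3,5-dihydroxyphenyl) group) joined C3(ring A)–C6(ring B). It is cut at the seven O–methyl bonds of a heptamethyl ether, then at C3(A)–C6(B) (decarboxylative arylation of a ring A C3 acid by a ring B C6 arylzinc), then at the styryl C–C bond of ring A (Suzuki–Miyaura) and in the resorcinol ring on C3 of ring B (grown from the C3 ester carbon and acetylacetone).
2. Both halves converge on one compound, the trans methyl 6-bromo-4-methoxy-2-aryl-2,3-dihydrobenzofuran-3-carboxylate 12.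
3. The strategy rests on this feature: in each dihydrobenzofuran, O1–C2(aryl) and a benzo ring oxygenated at C4 and C7a flank C3a. These are the atoms of a 5-oxygenated 2-arylchroman-4-one whose carbonyl carbon has left the ring. Shifting the benzo carbon (future C3a) from the carbonyl carbon to C3 forms C3–C3a, contracts the pyranone to the dihydrofuran and leaves the old carbonyl carbon as the C3 ester.
4. The C2 aryl group goes through that shift as 4-acetoxyphenyl, because a 4-methoxyphenyl group at C2 would itself migrate (isoflavone pathway). C2 is set by an enantioselective conjugate addition to the chromone.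
5. Ring order: pyranone of the chromone, then the dihydrofuran by contraction (common to rings A and B), then the resorcinol ring on ring B, then union of rings A and B, then deprotection.

Key step: step 5

Remark: the (S)-pyridine–oxazoline ligand is assumed to deliver aryl to the chromone face that gives (2R), as it does with cyclic enones, so the (R)-ligand is specified for the (2S) series; if the chromone responds in the opposite sense, the other ligand enantiomer is used.

**Route**

Step 1
Reactants: 1 1-(4-bromo-2,6-difluorophenyl)ethanone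
Product: 2 1-(4-bromo-2,6-dimethoxyphenyl)ethanone
Conditions: NaOMe (3 equiv), MeOH–DMF, 70 °C
Reagents that add atoms: sodium methoxide, [Na+].[O-]C
Why: Nucleophilic aromatic substitution (SNAr) in which both fluorides ortho to the acetyl group are displaced far faster than the para bromide, and the two methoxy groups then deactivate the ring so that the bromide stays.

Step 2
Reactants: 2 1-(4-bromo-2,6-dimethoxyphenyl)ethanone
Product: 3 1-(4-bromo-2-hydroxy-6-methoxyphenyl)ethanone
Conditions: BCl3 (1.2 equiv), CH2Cl2, −78 → 0 °C; aqueous work-up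
Reagents that add atoms: none
Why: Chelation-controlled Lewis acid ether cleavage in which BCl3 bridges the carbonyl oxygen and one ortho methoxy group, chloride removes that methyl group, and the boron chelate formed protects the second ether.

Step 3
Reactants: 3 1-(4-bromo-2-hydroxy-6-methoxyphenyl)ethanone
Product: 5 7-bromo-5-methoxy-4H-chromen-4-one, via enaminone 4 (not isolated)
Conditions: Me2NCH(OMe)2, toluene, 100 °C; then conc. HCl, CH2Cl2, 40 °C
Reagents that add atoms: N,N-dimethylformamide dimethyl acetal, COC(OC)N(C)C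
Why: Enaminone route to chromones, in which the acetyl methyl group condenses with the amide acetal and acid then lets the phenol add to the enaminone carbon and expel dimethylamine (addition–elimination), closing the pyranone.

Step 4
Reactants: 5 7-bromo-5-methoxy-4H-chromen-4-one, 6 4-acetoxyphenylboronic acid
Product: 7 4-[(2S)-7-bromo-5-methoxy-4-oxochroman-2-yl]phenyl acetate
Conditions: Pd(OCOCF3)2 (10 mol %), (R)-4-tert-butyl-2-(pyridin-2-yl)-4,5-dihydrooxazole (12 mol %), NH4PF6 (30 mol %), H2O (5 equiv), ClCH2CH2Cl, 60 °C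
Reagents that add atoms: none
Why: Enantioselective conjugate addition of an arylboronic acid to a chromone under cationic divalent palladium, in which the C2=C3 bond inserts into aryl–palladium on the face left open by the tert-butyl group of the ligand (this sets C2) and the palladium enolate is protonated, a cycle that never passes through zerovalent palladium and so leaves the aryl bromide alone.

Step 5
Reactants: 7 4-[(2S)-7-bromo-5-methoxy-4-oxochroman-2-yl]phenyl acetate
Product: 10 methyl (2S,3S)-2-(4-acetoxyphenyl)-6-bromo-4-methoxy-2,3-dihydrobenzofuran-3-carboxylate, via methyl enol ether 8 (not isolated), via trans C3 iodane 9 (not isolated)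
Conditions: PhI(OAc)2 (1.3 equiv), conc. H2SO4, HC(OMe)3, 0 → 25 °C
Reagents that add atoms: trimethyl orthoformate, COC(OC)OC
Why: In acidic trimethyl orthoformate the ketone of 7 is converted into its methyl enol ether 8, whose C3 attacks PhI(OAc)2 (trivalent iodine) on the face opposite the C2 aryl group while methanol adds to C4, giving the 2,3-trans iodane 9 with aryl and iodine both equatorial. The benzo carbon C4a, whose bond to C4 is antiperiplanar to the C3–I bond and which is pushed by the two methoxy oxygens on C4, then shifts from C4 to C3 with inversion at C3 as iodobenzene leaves, and the dimethoxycarbenium ion left at the old C4 gives up one methyl group to acetic acid and becomes the ester carbon. The closest known reaction type is the oxidative 1,2-aryl shift of aryl ketone enol ethers with hypervalent iodine or Tl(NO3)3 in orthoformate, which converts flavanones into methyl trans-2-aryl-2,3-dihydrobenzofuran-3-carboxylates. The dihydrofuran ring is closed by contraction of the six-membered pyranone through a bridged arenium transition state (C4a bonded to C3 and C4 at once), not by an end-to-end cyclisation, and the bond formed is C3–C3a of the benzofuran. C3 is controlled by C2, since anti addition of iodine followed by inversion puts the ester trans to the aryl group (2S,3S), which is also the more stable arrangement, and C2 itself is not involved. The step needs the ring-carbon shift to win over migration of the C2 aryl group (isoflavone pathway), over loss of a proton and iodobenzene (flavone) and over ionisation at C2; C4a is made electron-rich by O1 and the 5-methoxy group, and the C2 aryl group is carried as its acetate, which migrates poorly and does not stabilise a cation at C2.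

Step 6
Reactants: 10 methyl (2S,3S)-2-(4-acetoxyphenyl)-6-bromo-4-methoxy-2,3-dihydrobenzofuran-3-carboxylate
Product: 12 methyl (2S,3S)-6-bromo-4-methoxy-2-(4-methoxyphenyl)-2,3-dihydrobenzofuran-3-carboxylate, via phenol 11 (not isolated)
Conditions: K2CO3, MeOH, 0 → 25 °C; then concentrate, MeI, DMF, 25 °C
Reagents that add atoms: iodomethane, CI
Why: Transesterification of the aryl acetate by methanol and carbonate (degenerate for the methyl ester) followed by Williamson ether synthesis on the freed phenoxide, with C3 remaining trans because that is the stable arrangement of the enolisable centre.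

Step 7
Reactants: 12 methyl (2S,3S)-6-bromo-4-methoxy-2-(4-methoxyphenyl)-2,3-dihydrobenzofuran-3-carboxylate, 13 (E)-2-(4-methoxyphenyl)vinylboronic acid
Product: 14 methyl (2S,3S)-4-methoxy-2-(4-methoxyphenyl)-6-[(E)-2-(4-methoxyphenyl)ethenyl]-2,3-dihydrobenzofuran-3-carboxylate
Conditions: Pd(dppf)Cl2 (5 mol %), K2CO3, 1,4-dioxane–H2O, 80 °C
Reagents that add atoms: none
Why: Suzuki–Miyaura coupling of the aryl bromide with an (E)-alkenylboronic acid, which transfers the alkene with retention of geometry under a base too weak to enolise the ester.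

Step 8
Reactants: 14 methyl (2S,3S)-4-methoxy-2-(4-methoxyphenyl)-6-[(E)-2-(4-methoxyphenyl)ethenyl]-2,3-dihydrobenzofuran-3-carboxylate
Product: 15 (2S,3S)-4-methoxy-2-(4-methoxyphenyl)-6-[(E)-2-(4-methoxyphenyl)ethenyl]-2,3-dihydrobenzofuran-3-carboxylic acid
Conditions: LiOH·H2O, THF–MeOH–H2O, 25 °C; then 1 M HCl
Reagents that add atoms: lithium hydroxide, [Li+].[OH-]
Why: Saponification of the methyl ester, in which any enolisation at C3 returns the more stable trans acid and beta-elimination of O1 is disfavoured because the enolate p orbital is orthogonal to the C2–O1 bond of the five-membered ring.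

Step 9
Reactants: 15 (2S,3S)-4-methoxy-2-(4-methoxyphenyl)-6-[(E)-2-(4-methoxyphenyl)ethenyl]-2,3-dihydrobenzofuran-3-carboxylic acid
Product: 16 1,3-dioxoisoindolin-2-yl (2S,3S)-4-methoxy-2-(4-methoxyphenyl)-6-[(E)-2-(4-methoxyphenyl)ethenyl]-2,3-dihydrobenzofuran-3-carboxylate
Conditions: N-hydroxyphthalimide, N,N'-diisopropylcarbodiimide, DMAP (cat.), CH2Cl2, 25 °C
Reagents that add atoms: N-hydroxyphthalimide, O=C1c2ccccc2C(=O)N1O
Why: Carbodiimide (Steglich-type) esterification with N-hydroxyphthalimide gives the redox-active ester from which the C3 radical of ring A will be released.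

Step 10
Reactants: 12 methyl (2S,3S)-6-bromo-4-methoxy-2-(4-methoxyphenyl)-2,3-dihydrobenzofuran-3-carboxylate, 17 pentane-2,4-dione (acetylacetone)
Product: 19 1-[(2S,3S)-6-bromo-4-methoxy-2-(4-methoxyphenyl)-2,3-dihydrobenzofuran-3-yl]hexane-1,3,5-trione, via dilithio acetylacetone 18 (not isolated)
Conditions: 17 (3 equiv), LiN(i-Pr)2 (6 equiv), THF, −78 → 0 °C; then 12, −78 → 0 °C; AcOH quench
Reagents that add atoms: none
Why: Claisen-type C-acylation of a 1,3-diketone dianion at its terminal carbanion by an ester, run with excess dianion because the triketone formed is deprotonated at once, and expected to outrun proton transfer from the hindered tertiary C3–H.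

Step 11
Reactants: 19 1-[(2S,3S)-6-bromo-4-methoxy-2-(4-methoxyphenyl)-2,3-dihydrobenzofuran-3-yl]hexane-1,3,5-trione
Product: 21 5-[(2S,3S)-6-bromo-4-methoxy-2-(4-methoxyphenyl)-2,3-dihydrobenzofuran-3-yl]benzene-1,3-diol, via aldol adduct 20 (not isolated)
Conditions: KOH (2 M aq), MeOH, 25 → 50 °C; then HCl (aq)
Reagents that add atoms: none
Why: Base-mediated intramolecular aldol condensation of a 1,3,5-triketone to a 5-substituted resorcinol (the way heptane-2,4,6-trione gives orcinol), a 6-(enolendo)-exo-trig attack of the terminal methyl carbon on the ketone next to C3 followed by dehydration and enolisation to the aromatic ring, which is the thermodynamic sink of the reversible aldol equilibria.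

Step 12
Reactants: 21 5-[(2S,3S)-6-bromo-4-methoxy-2-(4-methoxyphenyl)-2,3-dihydrobenzofuran-3-yl]benzene-1,3-diol
Product: 22 (2S,3S)-6-bromo-3-(3,5-dimethoxyphenyl)-4-methoxy-2-(4-methoxyphenyl)-2,3-dihydrobenzofuran
Conditions: MeI, K2CO3, acetone, 56 °C
Reagents that add atoms: iodomethane, CI
Why: Williamson ether synthesis on both phenols under conditions that touch neither the aryl bromide nor the two benzylic stereocentres.

Step 13
Reactants: 22 (2S,3S)-6-bromo-3-(3,5-dimethoxyphenyl)-4-methoxy-2-(4-methoxyphenyl)-2,3-dihydrobenzofuran, 16 1,3-dioxoisoindolin-2-yl (2S,3S)-4-methoxy-2-(4-methoxyphenyl)-6-[(E)-2-(4-methoxyphenyl)ethenyl]-2,3-dihydrobenzofuran-3-carboxylate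
Product: 25 (2S,3S)-3-(3,5-dimethoxyphenyl)-4-methoxy-6-[(2S,3S)-4-methoxy-2-(4-methoxyphenyl)-6-[(E)-2-(4-methoxyphenyl)ethenyl]-2,3-dihydrobenzofuran-3-yl]-2-(4-methoxyphenyl)-2,3-dihydrobenzofuran, via aryllithium 23 (not isolated), via arylzinc chloride 24 (not isolated)
Conditions: 22 (2.5 equiv), n-BuLi, THF, −78 °C; ZnCl2, −78 → 25 °C; then 16, NiCl2·glyme (20 mol %), 4,4'-di-tert-butyl-2,2'-bipyridine (40 mol %), THF–DMF, 25 °C
Reagents that add atoms: none
Why: Nickel-catalysed decarboxylative Negishi-type arylation of a redox-active ester, in which bromine–lithium exchange and transmetalation give the arylzinc, an arylnickel species reduces the N-acyloxyphthalimide by single-electron transfer with loss of CO2 and phthalimide, and the benzylic C3 radical of ring A is captured and reductively eliminated on the face away from its C2 aryl group, which should give the trans C3(ring A)–C6(ring B) bond whatever the configuration of the acid.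

Step 14
Reactants: 25 (2S,3S)-3-(3,5-dimethoxyphenyl)-4-methoxy-6-[(2S,3S)-4-methoxy-2-(4-methoxyphenyl)-6-[(E)-2-(4-methoxyphenyl)ethenyl]-2,3-dihydrobenzofuran-3-yl]-2-(4-methoxyphenyl)-2,3-dihydrobenzofuran
Product: 26 5-[(2S,3S)-4-hydroxy-6-[(2S,3S)-4-hydroxy-2-(4-hydroxyphenyl)-6-[(E)-2-(4-hydroxyphenyl)ethenyl]-2,3-dihydrobenzofuran-3-yl]-2-(4-hydroxyphenyl)-2,3-dihydrobenzofuran-3-yl]benzene-1,3-diol (CNP0248228.2)
Conditions: BBr3 (excess), CH2Cl2, −78 → 0 °C; then MeOH, H2O
Reagents that add atoms: none
Why: Lewis acid cleavage of all seven aryl methyl ethers by BBr3 (bromide attacks the methyl group of each boron-bound ether), with no stereocentre involved and with the styryl group too remote from either C3 aryl group for an intramolecular arene–alkene cyclisation.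

**Compound list**

1 | 1-(4-bromo-2,6-difluorophenyl)ethanone | CC(=O)c1c(F)cc(Br)cc1F | starting material
2 | 1-(4-bromo-2,6-dimethoxyphenyl)ethanone | CC(=O)c1c(OC)cc(Br)cc1OC | intermediate
3 | 1-(4-bromo-2-hydroxy-6-methoxyphenyl)ethanone | CC(=O)c1c(O)cc(Br)cc1OC | intermediate
4 | (E)-1-(4-bromo-2-hydroxy-6-methoxyphenyl)-3-(dimethylamino)prop-2-en-1-one (not isolated) | CN(C)/C=C/C(=O)c1c(O)cc(Br)cc1OC | intermediate
5 | 7-bromo-5-methoxy-4H-chromen-4-one | COc1cc(Br)cc2occc(=O)c12 | intermediate
6 | 4-acetoxyphenylboronic acid | CC(=O)Oc1ccc(B(O)O)cc1 | starting material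
7 | 4-[(2S)-7-bromo-5-methoxy-4-oxochroman-2-yl]phenyl acetate | Brc1cc(OC)c2c(c1)O[C@H](c1ccc(OC(C)=O)cc1)CC2=O | intermediate
8 | 4-[(2S)-7-bromo-4,5-dimethoxy-2H-chromen-2-yl]phenyl acetate (not isolated) | Brc1cc(OC)c2c(c1)O[C@H](c1ccc(OC(C)=O)cc1)C=C2OC | intermediate
9 | 4-[(2R,3R)-3-[acetoxy(phenyl)-λ3-iodanyl]-7-bromo-4,4,5-trimethoxychroman-2-yl]phenyl acetate, 2,3-trans (not isolated) | Brc1cc(OC)c2c(c1)O[C@H](c1ccc(OC(C)=O)cc1)[C@@H](I(OC(C)=O)c1ccccc1)C2(OC)OC | intermediate
10 | methyl (2S,3S)-2-(4-acetoxyphenyl)-6-bromo-4-methoxy-2,3-dihydrobenzofuran-3-carboxylate, 2,3-trans | Brc1cc(OC)c2c(c1)O[C@H](c1ccc(OC(C)=O)cc1)[C@H]2C(=O)OC | intermediate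
11 | methyl (2S,3S)-6-bromo-2-(4-hydroxyphenyl)-4-methoxy-2,3-dihydrobenzofuran-3-carboxylate (not isolated) | Brc1cc(OC)c2c(c1)O[C@H](c1ccc(O)cc1)[C@H]2C(=O)OC | intermediate
12 | methyl (2S,3S)-6-bromo-4-methoxy-2-(4-methoxyphenyl)-2,3-dihydrobenzofuran-3-carboxylate, 2,3-trans | Brc1cc(OC)c2c(c1)O[C@H](c1ccc(OC)cc1)[C@H]2C(=O)OC | intermediate
13 | (E)-2-(4-methoxyphenyl)vinylboronic acid | COc1ccc(/C=C/B(O)O)cc1 | starting material
14 | methyl (2S,3S)-4-methoxy-2-(4-methoxyphenyl)-6-[(E)-2-(4-methoxyphenyl)ethenyl]-2,3-dihydrobenzofuran-3-carboxylate | COc1ccc(/C=C/c2cc(OC)c3c(c2)O[C@H](c2ccc(OC)cc2)[C@H]3C(=O)OC)cc1 | intermediate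
15 | (2S,3S)-4-methoxy-2-(4-methoxyphenyl)-6-[(E)-2-(4-methoxyphenyl)ethenyl]-2,3-dihydrobenzofuran-3-carboxylic acid | COc1ccc(/C=C/c2cc(OC)c3c(c2)O[C@H](c2ccc(OC)cc2)[C@H]3C(=O)O)cc1 | intermediate
16 | 1,3-dioxoisoindolin-2-yl (2S,3S)-4-methoxy-2-(4-methoxyphenyl)-6-[(E)-2-(4-methoxyphenyl)ethenyl]-2,3-dihydrobenzofuran-3-carboxylate | COc1ccc(/C=C/c2cc(OC)c3c(c2)O[C@H](c2ccc(OC)cc2)[C@H]3C(=O)ON2C(=O)c3ccccc3C2=O)cc1 | intermediate
17 | pentane-2,4-dione (acetylacetone) | CC(=O)CC(C)=O | starting material
18 | dilithium salt of the pentane-2,4-dione 1,3-dianion (not isolated) | [Li+].[Li+].[CH2-]C(=O)[CH-]C(C)=O | intermediate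
19 | 1-[(2S,3S)-6-bromo-4-methoxy-2-(4-methoxyphenyl)-2,3-dihydrobenzofuran-3-yl]hexane-1,3,5-trione | Brc1cc(OC)c2c(c1)O[C@H](c1ccc(OC)cc1)[C@H]2C(=O)CC(=O)CC(C)=O | intermediate
20 | 5-[(2S,3S)-6-bromo-4-methoxy-2-(4-methoxyphenyl)-2,3-dihydrobenzofuran-3-yl]-5-hydroxycyclohexane-1,3-dione (not isolated) | Brc1cc(OC)c2c(c1)O[C@H](c1ccc(OC)cc1)[C@H]2C1(O)CC(=O)CC(=O)C1 | intermediate
21 | 5-[(2S,3S)-6-bromo-4-methoxy-2-(4-methoxyphenyl)-2,3-dihydrobenzofuran-3-yl]benzene-1,3-diol | Brc1cc(OC)c2c(c1)O[C@H](c1ccc(OC)cc1)[C@H]2c1cc(O)cc(O)c1 | intermediate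
22 | (2S,3S)-6-bromo-3-(3,5-dimethoxyphenyl)-4-methoxy-2-(4-methoxyphenyl)-2,3-dihydrobenzofuran | Brc1cc(OC)c2c(c1)O[C@H](c1ccc(OC)cc1)[C@H]2c1cc(OC)cc(OC)c1 | intermediate
23 | [(2S,3S)-3-(3,5-dimethoxyphenyl)-4-methoxy-2-(4-methoxyphenyl)-2,3-dihydrobenzofuran-6-yl]lithium (not isolated) | [Li]c1cc(OC)c2c(c1)O[C@H](c1ccc(OC)cc1)[C@H]2c1cc(OC)cc(OC)c1 | intermediate
24 | chloro[(2S,3S)-3-(3,5-dimethoxyphenyl)-4-methoxy-2-(4-methoxyphenyl)-2,3-dihydrobenzofuran-6-yl]zinc (not isolated) | Cl[Zn]c1cc(OC)c2c(c1)O[C@H](c1ccc(OC)cc1)[C@H]2c1cc(OC)cc(OC)c1 | intermediate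
25 | (2S,3S)-3-(3,5-dimethoxyphenyl)-4-methoxy-6-[(2S,3S)-4-methoxy-2-(4-methoxyphenyl)-6-[(E)-2-(4-methoxyphenyl)ethenyl]-2,3-dihydrobenzofuran-3-yl]-2-(4-methoxyphenyl)-2,3-dihydrobenzofuran (heptamethyl ether of the target) | COc1ccc(/C=C/c2cc(OC)c3c(c2)O[C@H](c2ccc(OC)cc2)[C@H]3c2cc(OC)c3c(c2)O[C@H](c2ccc(OC)cc2)[C@H]3c2cc(OC)cc(OC)c2)cc1 | intermediate
26 | 5-[(2S,3S)-4-hydroxy-6-[(2S,3S)-4-hydroxy-2-(4-hydroxyphenyl)-6-[(E)-2-(4-hydroxyphenyl)ethenyl]-2,3-dihydrobenzofuran-3-yl]-2-(4-hydroxyphenyl)-2,3-dihydrobenzofuran-3-yl]benzene-1,3-diol (CNP0248228.2) | Oc1ccc(/C=C/c2cc(O)c3c(c2)O[C@H](c2ccc(O)cc2)[C@H]3c2cc(O)c3c(c2)O[C@H](c2ccc(O)cc2)[C@H]3c2cc(O)cc(O)c2)cc1 | target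

**Step count**

Total step count: 14. Longest linear sequence: 11 steps (steps 1–6, then 7–9 or 10–12, then 13 and 14).

**Steps most likely to fail**

Step 5 (ring contraction). The C2 aryl group may migrate, or a proton and iodobenzene may be lost to give the flavone, in place of the ring-carbon shift. Enol ether formation may be slow at the carbonyl flanked by the 5-methoxy group. The acid may methanolyse the aryl acetate or open the ring at C2 and erode the enantiopurity. The fallback separates the functionalisation of C3 from the shift and sets out from 7. Phenyltrimethylammonium tribromide in THF at 0 °C should give the 2,3-trans bromide 4-[(2R,3R)-3,7-dibromo-5-methoxy-4-oxochroman-2-yl]phenyl acetate F1. HC(OMe)3 with catalytic CF3SO3H in methanol should convert it into the ketal 4-[(2R,3R)-3,7-dibromo-4,4,5-trimethoxychroman-2-yl]phenyl acetate F2. AgBF4 in CH2Cl2–methanol then removes bromide and induces the same C4a shift with inversion (the silver- or zinc-halide-promoted 1,2-aryl shift of alpha-halo ketals to arylacetic esters). Aqueous work-up brings the route back at 10.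

Step 11 (resorcinol ring). The chain may fail to cyclise because both diketone units sit as unreactive enolates in base. The ring carbon C3 may attack the far carbonyl (spiro aldol). Hydroxide may cleave the triketone by a retro-Claisen reaction. The fallback activates the attacking carbon as a beta-keto acid and sets out from 19. LiN(i-Pr)2 (3.2 equiv) in THF forms the trianion, which CO2 should carboxylate at the terminal carbon to give 7-[(2S,3S)-6-bromo-4-methoxy-2-(4-methoxyphenyl)-2,3-dihydrobenzofuran-3-yl]-3,5,7-trioxoheptanoic acid F3. In dilute aqueous KOH at 25 °C the methylene between carboxylate and ketone attacks the ketone next to C3 and the ring aromatises to 2-[(2S,3S)-6-bromo-4-methoxy-2-(4-methoxyphenyl)-2,3-dihydrobenzofuran-3-yl]-4,6-dihydroxybenzoic acid F4. Heating F4 in water–dioxane at 100 °C decarboxylates this ortho- and para-hydroxylated acid and returns the route at 21.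

Step 13 (fragment union). The benzylic C3 radical may dimerise or be reduced before arylnickel captures it. Transmetalation from the electron-rich arylzinc may be slow, or the arylzinc may be protonated. The fallback couples two electrophiles under reducing conditions in place of a preformed organometallic and sets out from 22 and 16. Aryllithium 23 (n-BuLi, THF, −78 °C) is quenched with iodine to give (2S,3S)-3-(3,5-dimethoxyphenyl)-6-iodo-4-methoxy-2-(4-methoxyphenyl)-2,3-dihydrobenzofuran F5. F5 and 16 with NiBr2·glyme, 4,4'-di-tert-butyl-2,2'-bipyridine and Zn powder in N,N-dimethylacetamide at 25 °C (nickel-catalysed decarboxylative cross-electrophile coupling of N-acyloxyphthalimides with aryl iodides) should give 25, where the route is rejoined.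

**Further compounds**

F1 | step 5 | 4-[(2R,3R)-3,7-dibromo-5-methoxy-4-oxochroman-2-yl]phenyl acetate (2,3-trans) | Brc1cc(OC)c2c(c1)O[C@H](c1ccc(OC(C)=O)cc1)[C@@H](Br)C2=O
F2 | step 5 | 4-[(2R,3R)-3,7-dibromo-4,4,5-trimethoxychroman-2-yl]phenyl acetate (2,3-trans) | Brc1cc(OC)c2c(c1)O[C@H](c1ccc(OC(C)=O)cc1)[C@@H](Br)C2(OC)OC
F3 | step 11 | 7-[(2S,3S)-6-bromo-4-methoxy-2-(4-methoxyphenyl)-2,3-dihydrobenzofuran-3-yl]-3,5,7-trioxoheptanoic acid | Brc1cc(OC)c2c(c1)O[C@H](c1ccc(OC)cc1)[C@H]2C(=O)CC(=O)CC(=O)CC(=O)O
F4 | step 11 | 2-[(2S,3S)-6-bromo-4-methoxy-2-(4-methoxyphenyl)-2,3-dihydrobenzofuran-3-yl]-4,6-dihydroxybenzoic acid | Brc1cc(OC)c2c(c1)O[C@H](c1ccc(OC)cc1)[C@H]2c1cc(O)cc(O)c1C(=O)O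
F5 | step 13 | (2S,3S)-3-(3,5-dimethoxyphenyl)-6-iodo-4-methoxy-2-(4-methoxyphenyl)-2,3-dihydrobenzofuran | Ic1cc(OC)c2c(c1)O[C@H](c1ccc(OC)cc1)[C@H]2c1cc(OC)cc(OC)c1
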